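**Plan**

1. Numbering used throughout: dihydronaphthalene C1 (aryl), C2 (CH2OH), C3 (CHO), C4, C4a–C8a with C7–OH and C8–OMe; pendant ring = ring A, benzo ring = ring B, new carbocycle = ring C; cinnamoyl monomers are numbered ring C1–C6, side chain C7, C8, C9.
2. Enabling feature: both halves are guaiacyl C6–C3 units with a phenolic OH para to the side chain (ring A OH para to C1; C7–OH para to C4a). C2 and C3 are therefore the two like-polarity C8 carbons of two 4-hydroxycinnamoyl units, C1 is a quinone-methide carbon and C8a an ortho carbon of ring B.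
3. Retrosynthesis: the CHO/CH2OH pair goes back to two identical acyl groups; a tert-butyl group is placed next to each phenol; then C2–C3 and C1–C8a are cut together, leaving two molecules of one 5-tert-butylferuloyl camphorsultam imide.
4. Forward: aldehyde by bromination and methoxylation, Wittig olefination to the monomer, oxidative dimerisation (closes ring C), de-tert-butylation, reductive removal of both auxiliaries to the diol, selective allylic oxidation.
5. Stereochemistry: C2 is set by the sultam in the C–C coupling, C1 is set trans to C2 in the ring closure; the sultams make the antipodal skeletons diastereomeric and separable.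

Key step: step 5

Assumption: the bornane-10,2-sultam is taken to direct bond formation at the α-carbon of its N-enoyl derivatives in its usual sense (for the (2S)-sultam the C8 si face); if the radical coupling follows the opposite sense, the (2R)-sultam is used in the same sequence.

**Route**

Step 1
Reactants: 1 3-tert-butyl-4-hydroxybenzaldehyde
Product: 2 3-bromo-5-tert-butyl-4-hydroxybenzaldehyde
Conditions: Br2, AcOH, rt
Reagents that add atoms: bromine, BrBr
Why: Electrophilic aromatic bromination should go to the only free position ortho to the OH, since para carries CHO and the other ortho position carries tert-butyl.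

Step 2
Reactants: 2 3-bromo-5-tert-butyl-4-hydroxybenzaldehyde
Product: 3 3-tert-butyl-4-hydroxy-5-methoxybenzaldehyde
Conditions: NaOMe (excess), CuBr (cat.), DMF/MeOH, 110 °C; then aq. HCl
Reagents that add atoms: sodium methoxide, C[O-].[Na+]
Why: Ullmann-type copper-catalysed methoxylation of an aryl bromide ortho to a phenoxide is the standard way from 5-bromo-4-hydroxybenzaldehydes to the 5-methoxy compounds, and the non-enolisable aldehyde should survive.

Step 3
Reactants: 4 (2S)-bornane-10,2-sultam [(1R)-(+)-2,10-camphorsultam]; 5 bromoacetyl bromide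
Product: 6 N-(bromoacetyl)-(2S)-bornane-10,2-sultam
Conditions: NaH, THF, 0 °C to rt
Reagents that add atoms: none
Why: N-acylation of the sodium sulfonamide should occur at the acyl bromide carbon, the harder and more reactive electrophilic site, leaving the C–Br bond for the next step.

Step 4
Reactants: 3 3-tert-butyl-4-hydroxy-5-methoxybenzaldehyde; 6 N-(bromoacetyl)-(2S)-bornane-10,2-sultam; 7 triphenylphosphine
Product: 10 N-[(E)-3-(3-tert-butyl-4-hydroxy-5-methoxyphenyl)prop-2-enoyl]-(2S)-bornane-10,2-sultam, via phosphonium bromide 8 (not isolated), via phosphorus ylide 9 (not isolated)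
Conditions: 6 + 7, toluene, 60 °C; then 3, NaHCO3, toluene/H2O, 80 °C
Reagents that add atoms: none
Why: Wittig olefination with an imide-stabilised ylide tolerates the free phenol and should give the E-alkene under thermodynamic control.

Step 5
Reactants: 10 N-[(E)-3-(3-tert-butyl-4-hydroxy-5-methoxyphenyl)prop-2-enoyl]-(2S)-bornane-10,2-sultam (two molecules)
Product: 13 N,N'-[(1S,2R)-6-tert-butyl-1-(3-tert-butyl-4-hydroxy-5-methoxyphenyl)-7-hydroxy-8-methoxy-1,2-dihydronaphthalene-2,3-dicarbonyl]bis[(2S)-bornane-10,2-sultam], via bis(quinone methide) 11 (not isolated), via styrenyl quinone methide 12 (not isolated)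
Conditions: FeCl3·6H2O (2.2 equiv), acetone/H2O, 0 °C to rt; chromatography, then crystallisation
Reagents that add atoms: none
Why: Trivalent iron oxidises each phenol to a phenoxyl radical with spin at C8 (α to the imide); two radicals join C8–C8' (future C2–C3) to give 11, prototropy in one half restores its arene to give 12, and the ring carbon ortho to OMe then adds to the remaining quinone-methide carbon (future C1) before rearomatisation. The closest known reaction type is the oxidative dimerisation of sinapate-type 4-hydroxycinnamic esters and chiral imides to 1-aryl-1,2-dihydronaphthalene-2,3-dicarboxylic derivatives. Ring C closes by a 6-exo-trig Friedel–Crafts (vinylogous Michael) attack of ring B on the quinone methide, whose exocyclic C=C lies outside the ring being formed. C2 is controlled by the sultam, which should expose only the C8 si face of the s-cis N-enoyl unit (the face away from the flanking sulfonyl oxygen), and C1 is controlled by C2, the aryl group ending trans and pseudoaxial to the C2 acyl group. The step needs 8–8' coupling instead of 8–5' or 8–O–4' coupling, and ring closure ortho to OMe instead of para to it; the tert-butyl group secures both by occupying C5, screening the phenoxyl oxygen and the neighbouring C6, and activating the position para to itself. Because both auxiliaries remain attached, the (1S,2R) and (1R,2S) skeletons are diastereomers, so the wanted isomer can be purified.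

Step 6
Reactants: 13 the bis-tert-butyl dimer
Product: 14 N,N'-[(1S,2R)-7-hydroxy-1-(4-hydroxy-3-methoxyphenyl)-8-methoxy-1,2-dihydronaphthalene-2,3-dicarbonyl]bis[(2S)-bornane-10,2-sultam]
Conditions: AlCl3 (excess), MeNO2, toluene, rt to 40 °C
Reagents that add atoms: none
Why: Retro-Friedel–Crafts transalkylation: ipso-protonation ortho to each phenolic OH expels the tert-butyl cation, which toluene captures, while the electron-poor acrylimide alkene and both stereocentres should stay untouched.

Step 7
Reactants: 14 the de-tert-butylated bis-imide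
Product: 15 (1S,2R)-2,3-bis(hydroxymethyl)-1-(4-hydroxy-3-methoxyphenyl)-8-methoxy-1,2-dihydronaphthalen-7-ol
Conditions: i-Bu2AlH (excess), CH2Cl2/THF, −78 to 0 °C; aq. sodium potassium tartrate
Reagents that add atoms: none
Why: The electrophilic aluminium hydride should reduce both N-acyl sultams 1,2 through the aldehydes to the primary alcohols and release the auxiliary for recovery, without touching C1 or C2.

Step 8
Reactants: 15 the diol
Product: 16 vitedoin A, (1S,2R)-7-hydroxy-1-(4-hydroxy-3-methoxyphenyl)-2-(hydroxymethyl)-8-methoxy-1,2-dihydronaphthalene-3-carbaldehyde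
Conditions: activated MnO2, acetone, rt
Reagents that add atoms: none
Why: MnO2 allylic oxidation should convert only the cinnamyl-type primary alcohol on C3 into the enal and leave the saturated primary alcohol on C2 alone.

**Compound list**

1 | 3-tert-butyl-4-hydroxybenzaldehyde | O=Cc1ccc(O)c(C(C)(C)C)c1 | starting material
2 | 3-bromo-5-tert-butyl-4-hydroxybenzaldehyde | O=Cc1cc(Br)c(O)c(C(C)(C)C)c1 | intermediate
3 | 3-tert-butyl-4-hydroxy-5-methoxybenzaldehyde | COc1cc(C=O)cc(C(C)(C)C)c1O | intermediate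
4 | (2S)-bornane-10,2-sultam [(1R)-(+)-2,10-camphorsultam] | N1[C@H]2C[C@@H]3CC[C@@]2(CS1(=O)=O)C3(C)C | starting material
5 | bromoacetyl bromide | O=C(Br)CBr | starting material
6 | N-(bromoacetyl)-(2S)-bornane-10,2-sultam | O=C(CBr)N1[C@H]2C[C@@H]3CC[C@@]2(CS1(=O)=O)C3(C)C | intermediate
7 | triphenylphosphine | c1ccc(P(c2ccccc2)c2ccccc2)cc1 | starting material
8 | [2-oxo-2-((2S)-bornane-10,2-sultam-N-yl)ethyl]triphenylphosphonium bromide | [Br-].O=C(C[P+](c1ccccc1)(c1ccccc1)c1ccccc1)N1[C@H]2C[C@@H]3CC[C@@]2(CS1(=O)=O)C3(C)C | intermediate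
9 | N-[(triphenylphosphoranylidene)acetyl]-(2S)-bornane-10,2-sultam | O=C(C=P(c1ccccc1)(c1ccccc1)c1ccccc1)N1[C@H]2C[C@@H]3CC[C@@]2(CS1(=O)=O)C3(C)C | intermediate
10 | N-[(E)-3-(3-tert-butyl-4-hydroxy-5-methoxyphenyl)prop-2-enoyl]-(2S)-bornane-10,2-sultam | COc1cc(/C=C/C(=O)N2[C@H]3C[C@@H]4CC[C@@]3(CS2(=O)=O)C4(C)C)cc(C(C)(C)C)c1O | intermediate
11 | (2R,3R)-2,3-bis[(3-tert-butyl-5-methoxy-4-oxocyclohexa-2,5-dien-1-ylidene)methyl]butanedioyl bis[(2S)-bornane-10,2-sultam] (bis(quinone methide)) | COC1=CC(=C[C@@H](C(=O)N2[C@H]3C[C@@H]4CC[C@@]3(CS2(=O)=O)C4(C)C)[C@H](C(=O)N2[C@H]3C[C@@H]4CC[C@@]3(CS2(=O)=O)C4(C)C)C=C2C=C(OC)C(=O)C(C(C)(C)C)=C2)C=C(C(C)(C)C)C1=O | intermediate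
12 | (R)-3-[(3-tert-butyl-5-methoxy-4-oxocyclohexa-2,5-dien-1-ylidene)methyl]-2-[(E)-(3-tert-butyl-4-hydroxy-5-methoxyphenyl)methylidene]butanedioyl bis[(2S)-bornane-10,2-sultam] (styrenyl quinone methide) | COc1cc(/C=C(/C(=O)N2[C@H]3C[C@@H]4CC[C@@]3(CS2(=O)=O)C4(C)C)[C@H](C(=O)N2[C@H]3C[C@@H]4CC[C@@]3(CS2(=O)=O)C4(C)C)C=C2C=C(OC)C(=O)C(C(C)(C)C)=C2)cc(C(C)(C)C)c1O | intermediate
13 | N,N'-[(1S,2R)-6-tert-butyl-1-(3-tert-butyl-4-hydroxy-5-methoxyphenyl)-7-hydroxy-8-methoxy-1,2-dihydronaphthalene-2,3-dicarbonyl]bis[(2S)-bornane-10,2-sultam] | COc1cc([C@H]2c3c(cc(C(C)(C)C)c(O)c3OC)C=C(C(=O)N3[C@H]4C[C@@H]5CC[C@@]4(CS3(=O)=O)C5(C)C)[C@@H]2C(=O)N2[C@H]3C[C@@H]4CC[C@@]3(CS2(=O)=O)C4(C)C)cc(C(C)(C)C)c1O | intermediate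
14 | N,N'-[(1S,2R)-7-hydroxy-1-(4-hydroxy-3-methoxyphenyl)-8-methoxy-1,2-dihydronaphthalene-2,3-dicarbonyl]bis[(2S)-bornane-10,2-sultam] | COc1cc([C@H]2c3c(ccc(O)c3OC)C=C(C(=O)N3[C@H]4C[C@@H]5CC[C@@]4(CS3(=O)=O)C5(C)C)[C@@H]2C(=O)N2[C@H]3C[C@@H]4CC[C@@]3(CS2(=O)=O)C4(C)C)ccc1O | intermediate
15 | (1S,2R)-2,3-bis(hydroxymethyl)-1-(4-hydroxy-3-methoxyphenyl)-8-methoxy-1,2-dihydronaphthalen-7-ol | COc1cc([C@H]2c3c(ccc(O)c3OC)C=C(CO)[C@@H]2CO)ccc1O | intermediate
16 | vitedoin A, (1S,2R)-7-hydroxy-1-(4-hydroxy-3-methoxyphenyl)-2-(hydroxymethyl)-8-methoxy-1,2-dihydronaphthalene-3-carbaldehyde | COc1cc([C@H]2c3c(ccc(O)c3OC)C=C(C=O)[C@@H]2CO)ccc1O | target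

**Summary**

Total step count: 8. Longest linear sequence: 7 steps (1 → 2 → 3 → 10 → 13 → 14 → 15 → 16).

Steps most likely to fail:

Step 5. The radical–radical coupling may proceed with weak facial discrimination by the auxiliary, or the bulky imide may slow ring closure, so that the wanted diastereomer is hard to obtain pure. Fallback (stereochemistry by resolution instead of induction): from 3, Wittig olefination with methyl (triphenylphosphoranylidene)acetate should give methyl (E)-3-(3-tert-butyl-4-hydroxy-5-methoxyphenyl)prop-2-enoate F1. Its FeCl3·6H2O dimerisation in acetone/H2O, the best-precedented ester form of the reaction, should give the racemic trans diester F2. AlCl3 in toluene should remove the tert-butyl groups to give the racemic diester F3, and i-Bu2AlH should reduce it to the racemic diol, that is 15 together with its (1R,2S) enantiomer F4. F4 is removed by preparative chromatography on a chiral stationary phase, and the route is rejoined at 15.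

Step 6. The Lewis acid may also demethylate the guaiacyl ethers, transfer the activated acyl groups to toluene, or open and re-close the C1–C8a bond. Fallback (a blocking group removed without acid): from 6, the Wittig sequence of step 4 with commercial 5-bromovanillin should give N-[(E)-3-(3-bromo-4-hydroxy-5-methoxyphenyl)prop-2-enoyl]-(2S)-bornane-10,2-sultam F5. Its FeCl3·6H2O dimerisation should give the dibromo dimer F6; here ring closure para to bromine competes with closure ortho to it, so a regioisomer may have to be separated. Hydrodebromination with Pd(PPh3)4 (zerovalent palladium) and HCO2Na in DMF at 90 °C rejoins the route at 14.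

Step 8. Oxidation of the free phenols or dehydrogenation of ring C to the arylnaphthalene may compete with the allylic oxidation. Fallback (phenol protection): from 14, TBSCl/imidazole in DMF should give the bis(silyl ether) F7, i-Bu2AlH the protected diol F8, and MnO2 the protected enal F9. Bu4NF buffered with AcOH in THF at 0 °C then releases both phenols and rejoins the route at 16.

Further compounds
F1 | step 5 | methyl (E)-3-(3-tert-butyl-4-hydroxy-5-methoxyphenyl)prop-2-enoate | COC(=O)/C=C/c1cc(OC)c(O)c(C(C)(C)C)c1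
F2 | step 5 | racemic dimethyl trans-6-tert-butyl-1-(3-tert-butyl-4-hydroxy-5-methoxyphenyl)-7-hydroxy-8-methoxy-1,2-dihydronaphthalene-2,3-dicarboxylate (drawn as the (1S,2R) enantiomer) | COc1cc([C@H]2c3c(cc(C(C)(C)C)c(O)c3OC)C=C(C(=O)OC)[C@@H]2C(=O)OC)cc(C(C)(C)C)c1O
F3 | step 5 | racemic dimethyl trans-7-hydroxy-1-(4-hydroxy-3-methoxyphenyl)-8-methoxy-1,2-dihydronaphthalene-2,3-dicarboxylate (drawn as the (1S,2R) enantiomer) | COc1cc([C@H]2c3c(ccc(O)c3OC)C=C(C(=O)OC)[C@@H]2C(=O)OC)ccc1O
F4 | step 5 | (1R,2S)-2,3-bis(hydroxymethyl)-1-(4-hydroxy-3-methoxyphenyl)-8-methoxy-1,2-dihydronaphthalen-7-ol (enantiomer of 15, second component of the racemic diol) | COc1cc([C@@H]2c3c(ccc(O)c3OC)C=C(CO)[C@H]2CO)ccc1O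
F5 | step 6 | N-[(E)-3-(3-bromo-4-hydroxy-5-methoxyphenyl)prop-2-enoyl]-(2S)-bornane-10,2-sultam | COc1cc(/C=C/C(=O)N2[C@H]3C[C@@H]4CC[C@@]3(CS2(=O)=O)C4(C)C)cc(Br)c1O
F6 | step 6 | N,N'-[(1S,2R)-6-bromo-1-(3-bromo-4-hydroxy-5-methoxyphenyl)-7-hydroxy-8-methoxy-1,2-dihydronaphthalene-2,3-dicarbonyl]bis[(2S)-bornane-10,2-sultam] | COc1cc([C@H]2c3c(cc(Br)c(O)c3OC)C=C(C(=O)N3[C@H]4C[C@@H]5CC[C@@]4(CS3(=O)=O)C5(C)C)[C@@H]2C(=O)N2[C@H]3C[C@@H]4CC[C@@]3(CS2(=O)=O)C4(C)C)cc(Br)c1O
F7 | step 8 | bis(tert-butyldimethylsilyl) ether of 14 | COc1cc([C@H]2c3c(ccc(O[Si](C)(C)C(C)(C)C)c3OC)C=C(C(=O)N3[C@H]4C[C@@H]5CC[C@@]4(CS3(=O)=O)C5(C)C)[C@@H]2C(=O)N2[C@H]3C[C@@H]4CC[C@@]3(CS2(=O)=O)C4(C)C)ccc1O[Si](C)(C)C(C)(C)C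
F8 | step 8 | bis(tert-butyldimethylsilyl) ether of 15 | COc1cc([C@H]2c3c(ccc(O[Si](C)(C)C(C)(C)C)c3OC)C=C(CO)[C@@H]2CO)ccc1O[Si](C)(C)C(C)(C)C
F9 | step 8 | bis(tert-butyldimethylsilyl) ether of 16 | COc1cc([C@H]2c3c(ccc(O[Si](C)(C)C(C)(C)C)c3OC)C=C(C=O)[C@@H]2CO)ccc1O[Si](C)(C)C(C)(C)C
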